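**Strategy.** The chain of the target is read as a ring: butenolide carbon C4, the fourteen methylenes C1'–C14', the acetoxy-bearing C15' and its methyl C16' are the seventeen carbons of 2-methylcyclohexadecanone. A Baeyer–Villiger oxidation inserts oxygen between the carbonyl carbon (future C4) and the methyl-bearing α-carbon (future C15') with retention, so one operation fixes the chain length, differentiates both chain ends and delivers the (S)-carbinol; the seventeen-membered lactone it produces is a temporary ring that is opened again. The precursor is (S)-2-methylcyclohexadecanone, reached by auxiliary-controlled α-methylation of cyclohexadecanone. The butenolide (ring A) is closed last by an intramolecular Horner–Wadsworth–Emmons reaction.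

Key step: step 4

Numbering: ring A is O1, C2(=O), C3(CH3), C4, C5H2; the side chain runs C1'–C16' from C4, and C15' carries the acetate. The target is C23H40O4. The descriptor stays (S) from ketone 7 to target 20 because the inserted oxygen takes the CIP rank of the former carbonyl carbon.

Assumption: the lithium azaenolate of the sixteen-membered hydrazone is taken to have the same geometry as those of common-ring ketones (α-carbon substituent cis to the α'-carbon), so the (R)-auxiliary RAMP, not SAMP, leads to the (S)-ketone.

Step 1
Reactants: 1 cyclohexadecanone; 2 (R)-1-amino-2-(methoxymethyl)pyrrolidine (RAMP)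
Product: 3 (R)-N-cyclohexadecylidene-2-(methoxymethyl)pyrrolidin-1-amine
Conditions: TsOH·H2O (cat.), cyclohexane, reflux, Dean–Stark
Reagents that add atoms: RAMP 2, COC[C@H]1CCCN1N
Why: Acid-catalysed hydrazone formation from a ketone and an N,N-dialkylhydrazine is driven to completion by azeotropic removal of water, and the symmetric ketone can give only one constitutional hydrazone.

Step 2
Reactants: 3 (R)-N-cyclohexadecylidene-2-(methoxymethyl)pyrrolidin-1-amine; 4 iodomethane
Product: 6 (R)-2-(methoxymethyl)-N-[(2S)-2-methylcyclohexadecylidene]pyrrolidin-1-amine, via lithium azaenolate 5 (not isolated)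
Conditions: LiN(i-Pr)2, THF, 0 °C; then MeI, −100 °C → rt
Reagents that add atoms: iodomethane 4, CI
Why: In this auxiliary-controlled hydrazone α-alkylation the azaenolate 5, chelated by the methoxymethyl oxygen, should be methylated on the face away from the pyrrolidine substituent, which with the (R)-auxiliary sets the (S) α-carbon (the (S)-auxiliary is known to give (R)-2-methylcycloalkanones), and the product hydrazone is not deprotonated again, so monoalkylation is expected.

Step 3
Reactants: 6 (R)-2-(methoxymethyl)-N-[(2S)-2-methylcyclohexadecylidene]pyrrolidin-1-amine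
Product: 7 (S)-2-methylcyclohexadecanone
Conditions: sat. aq. (CO2H)2, Et2O, rt, vigorous stirring
Reagents that add atoms: water, O
Why: Mild two-phase acidic hydrazone hydrolysis should return the ketone without enolising the new α-stereocentre, the protonated auxiliary being held in the aqueous layer as its oxalate and recoverable.

Step 4
Reactants: 7 (S)-2-methylcyclohexadecanone
Product: 9 (S)-17-methyloxacycloheptadecan-2-one, via Criegee adduct 8 (not isolated)
Conditions: (CF3CO)2O, urea·H2O2, Na2HPO4, CH2Cl2, 0 °C → rt
Reagents that add atoms: trifluoroperacetic acid (made in the flask), OOC(=O)C(F)(F)F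
Why: The peracid adds to the C1 carbonyl to give the tetrahedral Criegee adduct 8, and the C1–C2 σ bond lying antiperiplanar to the O–O bond shifts from carbon to oxygen in concert with loss of trifluoroacetate. This is the Baeyer–Villiger oxidation of a 2-alkylcycloalkanone, a reaction type established for large-ring ketones. The seventeen-membered ring is closed not by end-to-end cyclisation but by insertion of one oxygen into the existing sixteen-membered carbocycle (ring enlargement by 1,2-shift), so neither high dilution nor a conformational bias is needed. The oxygen-bearing stereocentre (future C15') is inherited, not created: the migrating carbon keeps its configuration, so the (S) centre set in step 2 is transferred with retention. The selectivity required is migration of the secondary, methyl-bearing C2 in preference to the C16 methylene, which the better ability of the more substituted carbon to carry positive charge in the transition state secures. Na2HPO4 keeps the medium free of CF3CO2H, which would otherwise enolise 7 and erode the α-stereocentre before oxidation or open the lactone by transesterification.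

Step 5
Reactants: 9 (S)-17-methyloxacycloheptadecan-2-one
Product: 10 (S)-16-hydroxyheptadecanoic acid
Conditions: KOH, MeOH/H2O, 60 °C; then aq. HCl
Reagents that add atoms: water (as hydroxide from KOH), O
Why: Saponification cleaves the acyl–oxygen bond of the strain-free macrolactone and leaves the C–O bond of the stereocentre untouched, so the (S) configuration is carried over unchanged.

Step 6
Reactants: 10 (S)-16-hydroxyheptadecanoic acid; 11 acetic anhydride
Product: 13 (S)-16-acetoxyheptadecanoic acid, via mixed anhydride 12 (not isolated)
Conditions: Ac2O, pyridine, DMAP (cat.), CH2Cl2, rt; then H2O, rt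
Reagents that add atoms: acetic anhydride 11, CC(=O)OC(C)=O; water, O
Why: DMAP-catalysed O-acylation of the secondary alcohol proceeds with retention because the carbinol C–O bond is not broken, and the mixed anhydride 12 formed at the carboxyl end should be hydrolysed by water in pyridine while the acetate survives.

Step 7
Reactants: 13 (S)-16-acetoxyheptadecanoic acid; 14 trimethylsilyldiazomethane
Product: 17 (S)-18-bromo-17-oxooctadecan-2-yl acetate, via acid chloride 15 (not isolated), via diazoketone 16 (not isolated)
Conditions: (COCl)2, DMF (cat.), CH2Cl2, 0 °C → rt, evaporate; TMSCHN2, THF/MeCN, 0 °C → rt; 48% aq. HBr, 0 °C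
Reagents that add atoms: trimethylsilyldiazomethane 14, C[Si](C)(C)C=[N+]=[N-]; hydrogen bromide, Br
Why: Acid chloride formation, C-acylation of the diazoalkane (Arndt–Eistert-type diazoketone synthesis, chloride removing the silyl group) and protonation of the diazoketone followed by bromide displacement of N2 are standard operations that should tolerate the secondary acetate and leave the remote stereocentre alone.

Step 8
Reactants: 17 (S)-18-bromo-17-oxooctadecan-2-yl acetate; 18 2-(diethoxyphosphoryl)propanoic acid
Product: 20 (2S)-16-(4-methyl-5-oxo-2,5-dihydrofuran-3-yl)hexadecan-2-yl acetate, via keto phosphonate ester 19 (not isolated)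
Conditions: K2CO3, 18-crown-6 (cat.), MeCN, rt; then LiCl, DBU, 0 °C → rt
Reagents that add atoms: 2-(diethoxyphosphoryl)propanoic acid 18, CCOP(=O)(OCC)C(C)C(=O)O
Why: Carboxylate SN2 displacement on the α-bromoketone gives ester 19, whose phosphonate anion, generated by LiCl/DBU, adds to the ketone and expels diethyl phosphate in an intramolecular Horner–Wadsworth–Emmons reaction; the five-membered ring allows only one alkene geometry and the mild amine base spares the acetate.

**Compound list**

1 | cyclohexadecanone | O=C1CCCCCCCCCCCCCCC1 | starting material
2 | (R)-1-amino-2-(methoxymethyl)pyrrolidine (RAMP) | COC[C@H]1CCCN1N | starting material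
3 | (R)-N-cyclohexadecylidene-2-(methoxymethyl)pyrrolidin-1-amine | COC[C@H]1CCCN1N=C2CCCCCCCCCCCCCCC2 | intermediate
4 | iodomethane | CI | starting material
5 | lithium azaenolate of 3 (N-lithiated, C1=C2 with the ring carbons cis) | COC[C@H]1CCCN1N([Li])/C2=C/CCCCCCCCCCCCCC2 | intermediate (not isolated)
6 | (R)-2-(methoxymethyl)-N-[(2S)-2-methylcyclohexadecylidene]pyrrolidin-1-amine | C[C@H]1CCCCCCCCCCCCCCC1=NN2CCC[C@@H]2COC | intermediate
7 | (S)-2-methylcyclohexadecanone | C[C@H]1CCCCCCCCCCCCCCC1=O | intermediate (key-step precursor)
8 | Criegee adduct, (2S)-1-hydroxy-2-methylcyclohexadecyl trifluoroperacetate (C1 epimers) | C[C@H]1CCCCCCCCCCCCCCC1(O)OOC(=O)C(F)(F)F | intermediate (not isolated)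
9 | (S)-17-methyloxacycloheptadecan-2-one | C[C@H]1CCCCCCCCCCCCCCC(=O)O1 | intermediate (key-step product)
10 | (S)-16-hydroxyheptadecanoic acid | C[C@H](O)CCCCCCCCCCCCCCC(=O)O | intermediate
11 | acetic anhydride | CC(=O)OC(C)=O | starting material
12 | acetic (S)-16-acetoxyheptadecanoic anhydride | C[C@H](OC(C)=O)CCCCCCCCCCCCCCC(=O)OC(C)=O | intermediate (not isolated)
13 | (S)-16-acetoxyheptadecanoic acid | C[C@H](OC(C)=O)CCCCCCCCCCCCCCC(=O)O | intermediate
14 | trimethylsilyldiazomethane | C[Si](C)(C)C=[N+]=[N-] | starting material
15 | (S)-16-acetoxyheptadecanoyl chloride | C[C@H](OC(C)=O)CCCCCCCCCCCCCCC(=O)Cl | intermediate (not isolated)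
16 | (S)-18-diazo-17-oxooctadecan-2-yl acetate | C[C@H](OC(C)=O)CCCCCCCCCCCCCCC(=O)C=[N+]=[N-] | intermediate (not isolated)
17 | (S)-18-bromo-17-oxooctadecan-2-yl acetate | C[C@H](OC(C)=O)CCCCCCCCCCCCCCC(=O)CBr | intermediate
18 | 2-(diethoxyphosphoryl)propanoic acid (racemic) | CCOP(=O)(OCC)C(C)C(=O)O | starting material
19 | (17S)-17-acetoxy-2-oxooctadecyl 2-(diethoxyphosphoryl)propanoate (epimers at the phosphonate α-carbon) | C[C@H](OC(C)=O)CCCCCCCCCCCCCCC(=O)COC(=O)C(C)P(=O)(OCC)OCC | intermediate (not isolated)
20 | (2S)-16-(4-methyl-5-oxo-2,5-dihydrofuran-3-yl)hexadecan-2-yl acetate | CC(=O)O[C@@H](C)CCCCCCCCCCCCCCC1=C(C)C(=O)OC1 | target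

**Step count and risks**

Total steps: 8. Longest linear sequence: 8 steps (1 → 20).

Steps most likely to fail:

Step 4. The C16 methylene may migrate in competition with C2, or oxidation of the hindered macrocyclic carbonyl may stall while acid opens the lactone. The fallback sets out from 7 and returns at 10. Under equilibrating conditions (Me3SiCl, NaI, Et3N, MeCN) 7 is converted into the more substituted silyl enol ether 2-methyl-1-(trimethylsilyloxy)cyclohexadec-1-ene F1. Ozonolysis (O3, CH2Cl2/MeOH, −78 °C; Me2S) cleaves the C1=C2 bond to 16-oxoheptadecanoic acid F2. An (S)-selective alcohol dehydrogenase (NADH recycled with i-PrOH, phosphate buffer) then reduces the methyl ketone to 10. The ring is thus cut by alkene cleavage instead of oxygen insertion, and the carbinol configuration is set anew by the enzyme.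

Step 2. Incomplete control of azaenolate geometry or of the face of attack in the flexible sixteen-membered ring would lower the enantiomeric purity, which no later step of the route can raise. The fallback sets out from 1 and returns at 10, replacing auxiliary control by a resolution. Methylation of the lithium enolate of 1 (LiN(i-Pr)2, THF, −78 °C; MeI) gives racemic 2-methylcyclohexadecanone F3. Oxidation as in step 4 gives racemic 17-methyloxacycloheptadecan-2-one F4, which is opened with NaOMe in MeOH to racemic methyl 16-hydroxyheptadecanoate F5. Candida antarctica lipase B with vinyl acetate in MTBE should acetylate only the (R)-alcohol, giving methyl (R)-16-acetoxyheptadecanoate F6 and leaving methyl (S)-16-hydroxyheptadecanoate F7. After chromatographic separation, F7 is saponified (KOH, MeOH/H2O; then HCl) to 10.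

Step 8. The phosphonate anion, hindered by its α-methyl group, may add sluggishly to the ketone, so that acyl transfer, cleavage of the α-acyloxy ketone or base-induced isomerisation of the butenolide competes. The fallback sets out from 17 and returns at 20, forming the C3=C4 bond by addition and then elimination. Bromoketone 17 is esterified with 2-bromopropanoic acid (K2CO3, MeCN, rt) to (17S)-17-acetoxy-2-oxooctadecyl 2-bromopropanoate F8. Activated Zn dust in THF at reflux should effect an intramolecular Reformatsky addition to the hydroxy lactone (2S)-16-(3-hydroxy-4-methyl-5-oxooxolan-3-yl)hexadecan-2-yl acetate F9. Dehydration (SOCl2, pyridine, 0 °C; then Et3N to bring any unconjugated isomer into conjugation) gives 20.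

**Further compounds**

F1 | step 4 | 2-methyl-1-(trimethylsilyloxy)cyclohexadec-1-ene | CC1=C(O[Si](C)(C)C)CCCCCCCCCCCCCC1
F2 | step 4 | 16-oxoheptadecanoic acid | CC(=O)CCCCCCCCCCCCCCC(=O)O
F3 | step 2 | racemic 2-methylcyclohexadecanone | CC1CCCCCCCCCCCCCCC1=O
F4 | step 2 | racemic 17-methyloxacycloheptadecan-2-one | CC1CCCCCCCCCCCCCCC(=O)O1
F5 | step 2 | racemic methyl 16-hydroxyheptadecanoate | CC(O)CCCCCCCCCCCCCCC(=O)OC
F6 | step 2 | methyl (R)-16-acetoxyheptadecanoate | C[C@@H](OC(C)=O)CCCCCCCCCCCCCCC(=O)OC
F7 | step 2 | methyl (S)-16-hydroxyheptadecanoate | C[C@H](O)CCCCCCCCCCCCCCC(=O)OC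
F8 | step 8 | (17S)-17-acetoxy-2-oxooctadecyl 2-bromopropanoate | C[C@H](OC(C)=O)CCCCCCCCCCCCCCC(=O)COC(=O)C(C)Br
F9 | step 8 | (2S)-16-(3-hydroxy-4-methyl-5-oxooxolan-3-yl)hexadecan-2-yl acetate | C[C@H](OC(C)=O)CCCCCCCCCCCCCCC1(O)COC(=O)C1C
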